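**Strategy.** The cycloheptene ring (C1, C5–C10, daucane numbering) is disconnected at C1–C10 and C7–C8: a rhodium carbenoid from a vinyldiazoacetate cyclopropanates the vinyl group of a chiral 2-vinylcyclopentene (C7=C6–C5=C1), and the cis-divinylcyclopropane rearranges in the same flask by a [3,3] shift, a formal (4+3) cycloaddition. This closes the seven-membered ring last, creates the quaternary ring-fusion carbon C1 and delivers the C8=C9 alkene. It exploits the 1,4-diene pattern latent in that ring (C8=C9 and the C5–C6 bond): the new C5=C6 alkene is then hydroborated to set H5 and the C6 oxygen; isopropyl addition at C4 and a hydroxyl-directed reduction at C2 complete the cyclopentane.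

Key step: step 6

Remark 1 (numbering): daucane numbering is used throughout: C1 quaternary ring-fusion carbon (methyl C15), C2 (CH–O), C3, C4 (carbinol carbon, isopropyl C11–C13), C5 ring-fusion CH, C6 (CH–O), C7, C8 (methyl C14), C9, C10; β is the face of the C1 methyl group, and the cyclopentene precursors carry the same atom labels.
Remark 2 (assumption): the sense of induction of Rh2(S-DOSP)4 is taken from the usual model for cyclopropanation by this catalyst family; should the opposite sense be found, Rh2(R-DOSP)4 is used and nothing else changes.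
Remark 3: both ester groups of the target are angelates, (Z)-2-methylbut-2-enoates.

Step 1
Reactants: 1 (R)-4-[(tert-butyldimethylsilyl)oxy]cyclopent-2-en-1-one
Product: 3 (R)-4-[(tert-butyldimethylsilyl)oxy]-3-methylcyclopent-2-en-1-one, via lithium enolate 2 (not isolated)
Conditions: Me2CuLi, Et2O, −78 °C; then PhS(Cl)=NtBu, −78 °C to rt
Reagents that add atoms: lithium dimethylcuprate, [Li+].C[Cu-]C
Why: Gilman conjugate addition places the methyl group on C1 and the regiodefined enolate is dehydrogenated in the same flask by the Mukaiyama sulfinimidoyl chloride (α-sulfenylation, then syn-elimination), so the transient C1 stereocentre is erased and only the C2 centre of 1 remains.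

Step 2
Reactants: 3 (R)-4-[(tert-butyldimethylsilyl)oxy]-3-methylcyclopent-2-en-1-one
Product: 5 (R)-2-bromo-4-[(tert-butyldimethylsilyl)oxy]-3-methylcyclopent-2-en-1-one, via trans-dibromide 4 (not isolated)
Conditions: Br2, CH2Cl2, 0 °C; then Et3N, 0 °C to rt
Reagents that add atoms: bromine, BrBr
Why: Addition of bromine to the enone and triethylamine-induced E1cB loss of HBr (addition–elimination α-bromination) should place bromine on C5 without touching the C2 stereocentre.

Step 3
Reactants: 5 (R)-2-bromo-4-[(tert-butyldimethylsilyl)oxy]-3-methylcyclopent-2-en-1-one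
Product: 6 (R)-6-bromo-8-[(tert-butyldimethylsilyl)oxy]-7-methyl-1,4-dioxaspiro[4.4]non-6-ene
Conditions: (TMSOCH2)2, TMSOTf (cat.), CH2Cl2, −78 to −20 °C
Reagents that add atoms: 1,2-bis(trimethylsilyloxy)ethane, C[Si](C)(C)OCCO[Si](C)(C)C
Why: Noyori ketalisation masks the C4 ketone under conditions that should spare the silyl ether and leave the bromoalkene in place.

Step 4
Reactants: 6 (R)-6-bromo-8-[(tert-butyldimethylsilyl)oxy]-7-methyl-1,4-dioxaspiro[4.4]non-6-ene
Product: 7 (R)-8-[(tert-butyldimethylsilyl)oxy]-6-ethenyl-7-methyl-1,4-dioxaspiro[4.4]non-6-ene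
Conditions: CH2=CHSnBu3, Pd(PPh3)4 (cat.), toluene, 100 °C
Reagents that add atoms: tributyl(vinyl)stannane, C=C[Sn](CCCC)(CCCC)CCCC
Why: Stille cross-coupling of the alkenyl bromide installs C6=C7 and completes the 2-vinylcyclopentene diene.

Step 5
Reactants: 8 methyl but-3-enoate
Product: 9 methyl 2-diazobut-3-enoate
Conditions: p-ABSA, DBU, MeCN, 0 °C; used at once as a cold hexanes solution
Reagents that add atoms: 4-acetamidobenzenesulfonyl azide, CC(=O)Nc1ccc(cc1)S(=O)(=O)N=[N+]=[N-]
Why: Regitz-type diazo transfer to the allylic α-position of the β,γ-unsaturated ester should give the vinyldiazoacetate, which is used immediately because it slowly cyclises to a pyrazole.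

Step 6
Reactants: 7 (R)-8-[(tert-butyldimethylsilyl)oxy]-6-ethenyl-7-methyl-1,4-dioxaspiro[4.4]non-6-ene; 9 methyl 2-diazobut-3-enoate
Product: 11 methyl 2β-(tert-butyldimethylsilyloxy)-4,4-(ethylenedioxy)-11,12,13-trinordauca-5,8-dien-14-oate, via cis-divinylcyclopropane 10 (not isolated)
Conditions: Rh2(S-DOSP)4 (1 mol %), hexanes, −40 °C to rt, slow addition of 9; then toluene, 100 °C
Reagents that add atoms: none
Why: The rhodium carbenoid generated from 9 transfers its carbene carbon (C8) to the only monosubstituted alkene of 7 (C6=C7), and the cis-divinylcyclopropane 10 then undergoes a [3,3] (Cope) shift through a boat transition state that breaks C6–C8 and forms C1–C10. The closest known reaction type is the tandem cyclopropanation/Cope rearrangement of vinyldiazoacetates with 1,3-dienes (formal (4+3) cycloaddition), including cases that create a quaternary carbon at the diene terminus. The transient three-membered ring is closed by concerted (2+1) carbene transfer and the seven-membered ring by sigmatropic ring enlargement, suprafacial on both allyl units, so no polar endo or exo closure is involved. The new quaternary stereocentre C1 is dictated by the configuration of 10, which the chiral carboxylate catalyst sets (remark 2), and the β-OTBS group at C2 is matched because it sits on the outer face of the boat, anti to the incoming C10. The step needs site selectivity for C6=C7 over the tetrasubstituted C1=C5 alkene and the allylic C–H bonds (secured by sterics and the high alkene reactivity of donor/acceptor carbenoids) and a cis relation of the ethenyl and cyclopentenyl groups in 10 (inherent to these carbenoids). Heating completes the shift, which is slowed by the fully substituted C1 terminus, and leaves the ester-bearing C8=C9 alkene and the C5=C6 alkene for the next steps.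

Step 7
Reactants: 11 methyl 2β-(tert-butyldimethylsilyloxy)-4,4-(ethylenedioxy)-11,12,13-trinordauca-5,8-dien-14-oate
Product: 13 methyl 2β-(tert-butyldimethylsilyloxy)-4,4-(ethylenedioxy)-6α-hydroxy-11,12,13-trinordauc-8-en-14-oate, via alkylborane 12 (not isolated)
Conditions: BH3·THF, THF, 0 °C to rt; then H2O2, aq. NaOH, 0 °C
Reagents that add atoms: hydrogen peroxide, OO
Why: Hydroboration–oxidation should add syn across the electron-rich C5=C6 alkene (the C8=C9 enoate is deactivated), with boron at the less hindered C6 and hydrogen at C5 from the α-face opposite the angular C1 methyl, which sets the trans ring fusion (H5 α) and the 6α-hydroxyl together.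

Step 8
Reactants: 13 methyl 2β-(tert-butyldimethylsilyloxy)-4,4-(ethylenedioxy)-6α-hydroxy-11,12,13-trinordauc-8-en-14-oate
Product: 14 2β-(tert-butyldimethylsilyloxy)-4,4-(ethylenedioxy)-11,12,13-trinordauc-8-ene-6α,14-diol
Conditions: iBu2AlH, CH2Cl2, −78 to 0 °C
Reagents that add atoms: none
Why: 1,2-Reduction of the α,β-unsaturated ester by the aluminium hydride gives the allylic alcohol while ketal and silyl ether are inert.

Step 9
Reactants: 14 2β-(tert-butyldimethylsilyloxy)-4,4-(ethylenedioxy)-11,12,13-trinordauc-8-ene-6α,14-diol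
Product: 16 2β-(tert-butyldimethylsilyloxy)-4,4-(ethylenedioxy)-11,12,13-trinordauc-8-en-6α-ol, via allylic mesylate 15 (not isolated)
Conditions: MsCl, Et3N, CH2Cl2, −40 °C; then LiBHEt3, THF, −40 to 0 °C
Reagents that add atoms: none
Why: Selective sulfonylation of the primary allylic hydroxyl over the hindered secondary C6 hydroxyl and SN2 hydride displacement (allylic deoxygenation) should turn CH2OH into the C8 methyl group.

Step 10
Reactants: 16 2β-(tert-butyldimethylsilyloxy)-4,4-(ethylenedioxy)-11,12,13-trinordauc-8-en-6α-ol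
Product: 17 2β-(tert-butyldimethylsilyloxy)-6α-hydroxy-11,12,13-trinordauc-8-en-4-one
Conditions: PPTS (cat.), acetone/H2O, 50 °C
Reagents that add atoms: water, O
Why: Mild acid-catalysed ketal hydrolysis frees the C4 ketone while the hindered secondary silyl ether should survive and the β-hydroxy ketone is not dehydrated or epimerised at C5.

Step 11
Reactants: 17 2β-(tert-butyldimethylsilyloxy)-6α-hydroxy-11,12,13-trinordauc-8-en-4-one
Product: 18 2β-(tert-butyldimethylsilyloxy)dauc-8-ene-4β,6α-diol
Conditions: iPrMgCl, CeCl3 (anhydrous), THF, −78 to −20 °C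
Reagents that add atoms: isopropylmagnesium chloride, CC(C)[Mg]Cl
Why: Organocerium (Imamoto) 1,2-addition suppresses enolisation and hydride transfer, and the reagent should attack the C4 ketone from the α-face, anti to the C5–C6 bond, the C1 methyl and the C2 silyloxy group, giving the 4β-hydroxy-4α-isopropyl centre.

Step 12
Reactants: 18 2β-(tert-butyldimethylsilyloxy)dauc-8-ene-4β,6α-diol; 19 angelic acid
Product: 20 2β-(tert-butyldimethylsilyloxy)-4β-hydroxydauc-8-en-6α-yl (Z)-2-methylbut-2-enoate
Conditions: 19, 2,4,6-trichlorobenzoyl chloride, Et3N, toluene, rt; then 18, 80 °C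
Reagents that add atoms: none
Why: Yamaguchi esterification through the preformed mixed anhydride acylates the only free secondary hydroxyl (C6; the tertiary C4 hydroxyl does not react) and is the usual way to avoid Z-to-E isomerisation of the angeloyl group.

Step 13
Reactants: 20 2β-(tert-butyldimethylsilyloxy)-4β-hydroxydauc-8-en-6α-yl (Z)-2-methylbut-2-enoate
Product: 21 2β,4β-dihydroxydauc-8-en-6α-yl (Z)-2-methylbut-2-enoate
Conditions: HF·pyridine, pyridine, THF, 0 °C to rt
Reagents that add atoms: none
Why: Fluoride-mediated desilylation under buffered conditions should free the C2 hydroxyl without acyl migration or cleavage of the ester.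

Step 14
Reactants: 21 2β,4β-dihydroxydauc-8-en-6α-yl (Z)-2-methylbut-2-enoate
Product: 22 4β-hydroxy-2-oxodauc-8-en-6α-yl (Z)-2-methylbut-2-enoate
Conditions: Dess–Martin periodinane, pyridine, CH2Cl2, 0 °C to rt
Reagents that add atoms: none
Why: Dess–Martin oxidation of the only secondary alcohol gives the C2 ketone under buffered conditions that leave the tertiary C4 alcohol, the alkene and the angelate untouched.

Step 15
Reactants: 22 4β-hydroxy-2-oxodauc-8-en-6α-yl (Z)-2-methylbut-2-enoate
Product: 23 2α,4β-dihydroxydauc-8-en-6α-yl (Z)-2-methylbut-2-enoate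
Conditions: Me4NBH(OAc)3, MeCN/AcOH, −30 to 0 °C
Reagents that add atoms: none
Why: Evans–Saksena hydroxyl-directed reduction: the 4β-hydroxyl binds the triacetoxyborohydride and delivers hydride intramolecularly to the β-face of the C2 ketone, which should give the 2α-alcohol (trans-1,3-diol) that undirected attack anti to the C1 methyl would not give.

Step 16
Reactants: 23 2α,4β-dihydroxydauc-8-en-6α-yl (Z)-2-methylbut-2-enoate; 19 angelic acid
Product: 24 4β-hydroxydauc-8-ene-2α,6α-diyl bis[(Z)-2-methylbut-2-enoate]
Conditions: 19, 2,4,6-trichlorobenzoyl chloride, Et3N, toluene, rt; then 23, 80 °C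
Reagents that add atoms: none
Why: A second Yamaguchi angeloylation at the remaining secondary (C2) hydroxyl should complete the diester, the tertiary C4 hydroxyl staying free.

**Compound list**

1 | (R)-4-[(tert-butyldimethylsilyl)oxy]cyclopent-2-en-1-one | O=C1C=C[C@H](O[Si](C)(C)C(C)(C)C)C1 | starting material
2 | lithium 4-[(tert-butyldimethylsilyl)oxy]-3-methylcyclopent-1-en-1-olate (methyl trans to OTBS) | [Li+].[O-]C1=C[C@@H](C)[C@H](O[Si](C)(C)C(C)(C)C)C1 | intermediate
3 | (R)-4-[(tert-butyldimethylsilyl)oxy]-3-methylcyclopent-2-en-1-one | O=C1C=C(C)[C@H](O[Si](C)(C)C(C)(C)C)C1 | intermediate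
4 | 2,3-dibromo-4-[(tert-butyldimethylsilyl)oxy]-3-methylcyclopentan-1-one (bromines trans) | O=C1[C@@H](Br)[C@](C)(Br)[C@H](O[Si](C)(C)C(C)(C)C)C1 | intermediate
5 | (R)-2-bromo-4-[(tert-butyldimethylsilyl)oxy]-3-methylcyclopent-2-en-1-one | O=C1C(Br)=C(C)[C@H](O[Si](C)(C)C(C)(C)C)C1 | intermediate
6 | (R)-6-bromo-8-[(tert-butyldimethylsilyl)oxy]-7-methyl-1,4-dioxaspiro[4.4]non-6-ene | BrC1=C(C)[C@H](O[Si](C)(C)C(C)(C)C)CC12OCCO2 | intermediate
7 | (R)-8-[(tert-butyldimethylsilyl)oxy]-6-ethenyl-7-methyl-1,4-dioxaspiro[4.4]non-6-ene | C=CC1=C(C)[C@H](O[Si](C)(C)C(C)(C)C)CC12OCCO2 | intermediate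
8 | methyl but-3-enoate | C=CCC(=O)OC | starting material
9 | methyl 2-diazobut-3-enoate | C=CC(=[N+]=[N-])C(=O)OC | intermediate
10 | methyl 1-ethenyl-2-[(R)-8-(tert-butyldimethylsilyloxy)-7-methyl-1,4-dioxaspiro[4.4]non-6-en-6-yl]cyclopropane-1-carboxylate (ethenyl and cyclopentenyl cis) | C=C[C@@]1(C(=O)OC)C[C@H]1C2=C(C)[C@H](O[Si](C)(C)C(C)(C)C)CC23OCCO3 | intermediate
11 | methyl 2β-(tert-butyldimethylsilyloxy)-4,4-(ethylenedioxy)-11,12,13-trinordauca-5,8-dien-14-oate | COC(=O)C1=CC[C@@]2(C)[C@H](O[Si](C)(C)C(C)(C)C)CC3(OCCO3)C2=CC1 | intermediate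
12 | 6α-boranyl (monoalkylborane) adduct of 11, 5αH | [BH2][C@H]1CC(C(=O)OC)=CC[C@@]2(C)[C@H](O[Si](C)(C)C(C)(C)C)CC3(OCCO3)[C@H]12 | intermediate
13 | methyl 2β-(tert-butyldimethylsilyloxy)-4,4-(ethylenedioxy)-6α-hydroxy-11,12,13-trinordauc-8-en-14-oate | O[C@H]1CC(C(=O)OC)=CC[C@@]2(C)[C@H](O[Si](C)(C)C(C)(C)C)CC3(OCCO3)[C@H]12 | intermediate
14 | 2β-(tert-butyldimethylsilyloxy)-4,4-(ethylenedioxy)-11,12,13-trinordauc-8-ene-6α,14-diol | O[C@H]1CC(CO)=CC[C@@]2(C)[C@H](O[Si](C)(C)C(C)(C)C)CC3(OCCO3)[C@H]12 | intermediate
15 | 14-O-methanesulfonate of 14 | O[C@H]1CC(COS(C)(=O)=O)=CC[C@@]2(C)[C@H](O[Si](C)(C)C(C)(C)C)CC3(OCCO3)[C@H]12 | intermediate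
16 | 2β-(tert-butyldimethylsilyloxy)-4,4-(ethylenedioxy)-11,12,13-trinordauc-8-en-6α-ol | O[C@H]1CC(C)=CC[C@@]2(C)[C@H](O[Si](C)(C)C(C)(C)C)CC3(OCCO3)[C@H]12 | intermediate
17 | 2β-(tert-butyldimethylsilyloxy)-6α-hydroxy-11,12,13-trinordauc-8-en-4-one | O[C@H]1CC(C)=CC[C@@]2(C)[C@H](O[Si](C)(C)C(C)(C)C)CC(=O)[C@H]12 | intermediate
18 | 2β-(tert-butyldimethylsilyloxy)dauc-8-ene-4β,6α-diol | O[C@H]1CC(C)=CC[C@@]2(C)[C@H](O[Si](C)(C)C(C)(C)C)C[C@@](O)(C(C)C)[C@H]12 | intermediate
19 | angelic acid, (Z)-2-methylbut-2-enoic acid | C/C=C(/C)C(O)=O | starting material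
20 | 2β-(tert-butyldimethylsilyloxy)-4β-hydroxydauc-8-en-6α-yl (Z)-2-methylbut-2-enoate | C/C=C(/C)C(=O)O[C@H]1CC(C)=CC[C@@]2(C)[C@H](O[Si](C)(C)C(C)(C)C)C[C@@](O)(C(C)C)[C@H]12 | intermediate
21 | 2β,4β-dihydroxydauc-8-en-6α-yl (Z)-2-methylbut-2-enoate | C/C=C(/C)C(=O)O[C@H]1CC(C)=CC[C@@]2(C)[C@H](O)C[C@@](O)(C(C)C)[C@H]12 | intermediate
22 | 4β-hydroxy-2-oxodauc-8-en-6α-yl (Z)-2-methylbut-2-enoate | C/C=C(/C)C(=O)O[C@H]1CC(C)=CC[C@@]2(C)C(=O)C[C@@](O)(C(C)C)[C@H]12 | intermediate
23 | 2α,4β-dihydroxydauc-8-en-6α-yl (Z)-2-methylbut-2-enoate | C/C=C(/C)C(=O)O[C@H]1CC(C)=CC[C@@]2(C)[C@@H](O)C[C@@](O)(C(C)C)[C@H]12 | intermediate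
24 | 4β-hydroxydauc-8-ene-2α,6α-diyl bis[(Z)-2-methylbut-2-enoate] (CNP0303897.1) | C/C=C(/C)C(=O)O[C@H]1CC(C)=CC[C@@]2(C)[C@@H](OC(=O)/C(C)=C\C)C[C@@](O)(C(C)C)[C@H]12 | target

**Total step count:** 16. **Longest linear sequence:** 15 steps (steps 1–4 and 6–16; step 5 is the side branch to 9).

**Steps most likely to fail**

Step 6. The [3,3] shift onto the fully substituted C1 terminus may be slow. The carbenoid could then be diverted (insertion into the activated allylic C2–H bond, pyrazole formation from 9), or the cyclopropane could lose its configuration before ring closure, which would erode the C1 configuration. The fallback sets out from 3 and returns at 17. A Hosomi–Sakurai conjugate allylation of 3 (allyltrimethylsilane, TiCl4, CH2Cl2, −78 °C) should add the allyl group at C1 anti to the silyloxy group. The titanium enolate is trapped in the same flask with freshly prepared 3-methylbut-3-enal to give the aldol adduct 3-allyl-4-[(tert-butyldimethylsilyl)oxy]-2-(1-hydroxy-3-methylbut-3-en-1-yl)-3-methylcyclopentan-1-one F1. Ring-closing metathesis (second-generation Grubbs catalyst, CH2Cl2, 40 °C) then closes the cycloheptene to 17 after separation of the C6 epimers. This path is shorter but gives up the stereospecific hydroboration, so C5 and C6 would rest on the aldol step; that is why it is not the main route.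

Step 11. The hindered, enolisable ketone may be deprotonated or reduced by hydride transfer from the secondary organometallic instead of being alkylated, and the C6 alkoxide may trigger retro-aldol cleavage. The fallback sets out from 17 and returns at 18. Isopropenylmagnesium bromide with CeCl3 (THF, −78 °C), which cannot transfer a β-hydride, should add from the same α-face to give 2β-(tert-butyldimethylsilyloxy)dauca-8,11-diene-4β,6α-diol F2. Its 1,1-disubstituted alkene is then hydrogenated selectively in the presence of the trisubstituted ring alkene (H2, RhCl(PPh3)3, benzene, rt) to give 18.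

Step 16. Acyl transfer to the neopentyl C2 hydroxyl may be sluggish, and prolonged heating of the activated angeloyl unit may isomerise it to the E (tigloyl) isomer. The fallback sets out from 23 and returns at 24. Compound 23 is esterified at C2 with 2-[bis(2,2,2-trifluoroethoxy)phosphoryl]propanoic acid (DCC, DMAP, CH2Cl2) to give 4β-hydroxy-6α-[(Z)-2-methylbut-2-enoyloxy]dauc-8-en-2α-yl 2-[bis(2,2,2-trifluoroethoxy)phosphoryl]propanoate F3 (epimers at the phosphonate-bearing carbon). A Still–Gennari olefination with acetaldehyde (KN(SiMe3)2, 18-crown-6, THF, −78 °C) then builds the Z-configured 2-methylbut-2-enoate in place and should give 24.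

**Further compounds**

F1 | step 6 | 3-allyl-4-[(tert-butyldimethylsilyl)oxy]-2-(1-hydroxy-3-methylbut-3-en-1-yl)-3-methylcyclopentan-1-one | C=C(C)C[C@H](O)[C@H]1C(=O)C[C@@H](O[Si](C)(C)C(C)(C)C)[C@]1(C)CC=C
F2 | step 11 | 2β-(tert-butyldimethylsilyloxy)dauca-8,11-diene-4β,6α-diol | O[C@H]1CC(C)=CC[C@@]2(C)[C@H](O[Si](C)(C)C(C)(C)C)C[C@@](O)(C(C)=C)[C@H]12
F3 | step 16 | 4β-hydroxy-6α-[(Z)-2-methylbut-2-enoyloxy]dauc-8-en-2α-yl 2-[bis(2,2,2-trifluoroethoxy)phosphoryl]propanoate | C/C=C(/C)C(=O)O[C@H]1CC(C)=CC[C@@]2(C)[C@@H](OC(=O)C(C)P(=O)(OCC(F)(F)F)OCC(F)(F)F)C[C@@](O)(C(C)C)[C@H]12
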